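Readings and results come from a simulation with made-up constants; noise was put on by code.

An easy step first: if each initiator begins one chain and every free monomer ends in a chain, the length is free monomer charged over initiator charged, which for the new flask is 20.0.

common to all: initiator 20 mM

| run | free monomer | transfer agent | remark | time |
|---|---|---|---|---|
| Saturday's | 0.56 M | 0.040 M | run made earlier |  |
| Sunday's | 0.88 M | 0.040 M | run made earlier |  |
| flask | 0.40 M | 0.0400 M |  | 2.5 h |

- Saturday's (time / h: monomer in chains / %, free monomer / %): 0.667: 30.7, 11.8; 1.33: 33.0, 1.3; 2.00: 33.5, 0.2; 2.50: 32.8, 0.1
- Sunday's (time / h: monomer in chains / %, free monomer / %): 0.667: 30.5, 10.7; 1.33: 32.0, 1.8; 2.00: 32.6, 0.6; 2.50: 32.3, 0.1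

(each reading ± 0.3 percentage points)

- the average divides the monomer in chains by the number of chains begun, living and dead together
- the earlier runs do not show the number of chains; that part of a forecast is a guess

- whether the average number of monomer units in a chain (chains begun, living or dead) reaches 4.0 by 2.5 h (yes / no)
- average number of monomer units in a chain (chains begun, living or dead) at 2.5 h

Saturday's and Sunday's runs break the second premise of that rule. Free monomer falls to 0.1% and 0.1% of its charge, yet monomer in chains levels off. The mean of the last two readings of both runs is 32.8%; I call it the chain share, the fraction of the free monomer charged that ends in chains, which is a selectivity in the usual term. Between the two runs the charge changes by a factor of 1.57, while the share moves by 0.7 percentage points, against a scatter of 0.3 points on a reading. So I carry it to the new flask, although that charge lies below both runs.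

In the new flask initiator is 5.00% of the free monomer charge, so one chain per initiator gives a length of 6.56. The runs do not show the chain count, so this step is a guess. Its border is the transfer agent, charged at 10.0% of the free monomer. At this chain share the length wanted allows chains up to 8.20% of the free monomer charge, more than the initiator provides, so my yes holds unless over 32.0% of the transfer agent charge begins new chains, one chain each. I commit to yes, at about 6.56.

The forecast differs, with no and a length of 3, lower than mine, on the ground that “the high transfer agent-to-monomer ratio favours substantial transfer”.

The new flask gives yes, with a length of 7.05 at 2.5 h, by these steps:

    free monomer → uncatalysed product (k = 0.0388 min⁻¹)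
    living end + transfer agent → dead chain (kL = 0.625 L mol⁻¹ min⁻¹)
    free monomer + living end → monomer in chains + living end, rate k3*[living end]*[free monomer] (k = 1.28 L mol⁻¹ min⁻¹)
    initiator → spent initiator (k = 0.160 min⁻¹)
    free monomer + initiator → living end + monomer in chains (k = 6.67 L mol⁻¹ min⁻¹)

At that time living end, dead chain and spent initiator together come to 100% of the initiator charge. Living end and dead chain, the chains begun, are 4.71% of the free monomer charge, and the chain share divided by that fraction is 6.96.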